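**Strategy.** The tetrahydropyran ring (O1, C2 aryl, C3, C4 acetoxy, C5, C6 arylethyl) is read as a cyclised β-hydroxy enone: O1 on C2 stands 1,3 to the C4 oxygen, and C6 is the β-carbon of a C4 ketone. The ring is therefore cut at C3–C4 and O1–C6. An (R)-chlorohydrin holding O1, C2 and C3 is converted into its O,C-dilithio form, which acylates an (E)-Weinreb enamide (C4–C6 plus side chain). The released hydroxy enone closes by 6-endo oxa-Michael addition to the 2,6-cis pyranone in the same operation. C2, set by CBS reduction, controls C6 and, through the chair, C4.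

Key step: step 7

Remark: compounds 1, 5 and 8 are taken as commercial; ring atoms are numbered O1, C2 (aryl-bearing), C3, C4 (acetoxy-bearing), C5, C6 (arylethyl-bearing) throughout.

Step 1
Reactants: 1 methyl 3,4-dihydroxy-5-methoxybenzoate
Product: 2 methyl 3,4-bis(benzyloxy)-5-methoxybenzoate
Conditions: BnBr, K2CO3, DMF, 60 °C
Reagents that add atoms: benzyl bromide, BrCc1ccccc1
Why: Williamson ether synthesis; both phenoxides are alkylated by the benzylic bromide while the methyl ester is inert to K2CO3 in DMF.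

Step 2
Reactants: 2 methyl 3,4-bis(benzyloxy)-5-methoxybenzoate
Product: 3 1-[3,4-bis(benzyloxy)-5-methoxyphenyl]-2-chloroethan-1-one
Conditions: ICH2Cl, MeLi·LiBr, THF/Et2O, −78 °C; then AcOH, −78 °C
Reagents that add atoms: chloroiodomethane, ClCI
Why: Nucleophilic acyl substitution by the carbenoid chloromethyllithium, made by iodine–lithium exchange in the presence of the ester; the tetrahedral adduct persists at −78 °C, so the chloromethyl ketone is released only on the cold acid quench and a second addition is avoided.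

Step 3
Reactants: 3 1-[3,4-bis(benzyloxy)-5-methoxyphenyl]-2-chloroethan-1-one
Product: 4 (R)-1-[3,4-bis(benzyloxy)-5-methoxyphenyl]-2-chloroethan-1-ol
Conditions: (R)-2-methyl-CBS-oxazaborolidine (10 mol %), BH3·SMe2, THF, 0 °C; MeOH
Reagents that add atoms: none
Why: Corey–Bakshi–Shibata reduction; the aryl group takes the large-group position in the catalyst–borane–ketone complex, so hydride delivery to one face should set the carbinol center as R (the spatial sense of an (S)-1-arylethanol, because CH2Cl outranks aryl).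

Step 4
Reactants: 5 3-(4-hydroxy-3-methoxyphenyl)propan-1-ol
Product: 6 3-[4-(benzyloxy)-3-methoxyphenyl]propan-1-ol
Conditions: BnBr, K2CO3, acetone, reflux
Reagents that add atoms: benzyl bromide, BrCc1ccccc1
Why: Williamson ether synthesis, chemoselective because only the phenol is deprotonated by K2CO3 and the aliphatic alcohol stays free.

Step 5
Reactants: 6 3-[4-(benzyloxy)-3-methoxyphenyl]propan-1-ol
Product: 7 3-[4-(benzyloxy)-3-methoxyphenyl]propanal
Conditions: PhI(OAc)2, TEMPO (cat.), CH2Cl2, rt
Reagents that add atoms: none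
Why: TEMPO-catalysed oxoammonium oxidation with PhI(OAc)2 as terminal oxidant stops at the aldehyde under anhydrous conditions and leaves the electron-rich arene and the benzyl ether untouched.

Step 6
Reactants: 7 3-[4-(benzyloxy)-3-methoxyphenyl]propanal; 8 diethyl {2-[methoxy(methyl)amino]-2-oxoethyl}phosphonate
Product: 9 (E)-5-[4-(benzyloxy)-3-methoxyphenyl]-N-methoxy-N-methylpent-2-enamide
Conditions: NaH, THF, 0 °C to rt
Reagents that add atoms: none
Why: Horner–Wadsworth–Emmons olefination with a stabilised phosphonate anion, which should give the (E)-enamide through the thermodynamically favoured oxaphosphetane.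

Step 7
Reactants: 4 (R)-1-[3,4-bis(benzyloxy)-5-methoxyphenyl]-2-chloroethan-1-ol; 9 (E)-5-[4-(benzyloxy)-3-methoxyphenyl]-N-methoxy-N-methylpent-2-enamide
Product: 12 (2S,6S)-2-[3,4-bis(benzyloxy)-5-methoxyphenyl]-6-{2-[4-(benzyloxy)-3-methoxyphenyl]ethyl}tetrahydro-4H-pyran-4-one, via dilithio species 10 (not isolated), via hydroxy enone 11 (not isolated)
Conditions: n-BuLi, THF, −78 °C; LiC10H8 (lithium naphthalenide, 2 equiv), −78 °C; 9, −78 to −40 °C; AcOH; then DBU (cat.), 0 °C to rt
Reagents that add atoms: none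
Why: Electron transfer from the naphthalene radical anion to the C–Cl bond of the lithium alkoxide of 4 gives the O,C-dilithio species 10, which resists β-elimination at −78 °C because it would have to expel Li2O; its carbanion (C3) adds 1,2 to the Weinreb amide carbon (C4) of 9, and the N-methoxy chelate holds the tetrahedral adduct until the acid quench releases hydroxy enone 11. The closest known reaction types are the Weinreb ketone synthesis with a β-oxido organolithium and the base-catalysed intramolecular oxa-Michael addition. With catalytic DBU the C2 hydroxyl adds to the enone β-carbon C6 in a 6-endo-trig closure that forms the O1–C6 bond and the tetrahydropyranone ring. The C2 center comes unchanged from 4, and it controls the new C6 center because a chair-like closure with aryl and arylethyl groups both equatorial is favoured and the reversible addition funnels material to the 2,6-cis ketone. The step needs C- over O-acylation and 1,2- over 1,4-addition, which the more nucleophilic carbanion and the chelating Weinreb amide should secure, and it needs the benzylic β-hydroxy ketone not to dehydrate, which short exposure to a weak, catalytic base at low temperature should secure.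

Step 8
Reactants: 12 (2S,6S)-2-[3,4-bis(benzyloxy)-5-methoxyphenyl]-6-{2-[4-(benzyloxy)-3-methoxyphenyl]ethyl}tetrahydro-4H-pyran-4-one
Product: 14 (2S,4S,6S)-2-[3,4-bis(benzyloxy)-5-methoxyphenyl]-6-{2-[4-(benzyloxy)-3-methoxyphenyl]ethyl}tetrahydro-2H-pyran-4-yl acetate, via lithium alkoxide 13 (not isolated)
Conditions: LiBH(s-Bu)3, THF, −78 °C; then Ac2O, DMAP (cat.), −78 °C to rt
Reagents that add atoms: acetic anhydride, CC(=O)OC(C)=O
Why: Diastereoselective ketone reduction with a bulky trialkylborohydride followed by O-acylation; with the C2 and C6 substituents equatorial in the chair, hydride attacks C4 from the equatorial direction and sets the axial (4S) alkoxide trans to both substituents, which Ac2O traps with retention.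

Step 9
Reactants: 14 (2S,4S,6S)-2-[3,4-bis(benzyloxy)-5-methoxyphenyl]-6-{2-[4-(benzyloxy)-3-methoxyphenyl]ethyl}tetrahydro-2H-pyran-4-yl acetate
Product: 15 (2S,4S,6S)-2-(3,4-dihydroxy-5-methoxyphenyl)-6-[2-(4-hydroxy-3-methoxyphenyl)ethyl]tetrahydro-2H-pyran-4-yl acetate
Conditions: H2 (1 atm), 10% Pd/C, EtOAc, rt
Reagents that add atoms: none
Why: Catalytic hydrogenolysis of the three aryl benzyl ethers over Pd/C under neutral conditions should free the phenols without touching the acetate or the stereocenters.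

**Compound list**

1 | methyl 3,4-dihydroxy-5-methoxybenzoate | COC(=O)c1cc(O)c(O)c(OC)c1 | starting material
2 | methyl 3,4-bis(benzyloxy)-5-methoxybenzoate | COC(=O)c1cc(OCc2ccccc2)c(OCc2ccccc2)c(OC)c1 | intermediate
3 | 1-[3,4-bis(benzyloxy)-5-methoxyphenyl]-2-chloroethan-1-one | O=C(CCl)c1cc(OCc2ccccc2)c(OCc2ccccc2)c(OC)c1 | intermediate
4 | (R)-1-[3,4-bis(benzyloxy)-5-methoxyphenyl]-2-chloroethan-1-ol | O[C@@H](CCl)c1cc(OCc2ccccc2)c(OCc2ccccc2)c(OC)c1 | intermediate
5 | 3-(4-hydroxy-3-methoxyphenyl)propan-1-ol | COc1cc(CCCO)ccc1O | starting material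
6 | 3-[4-(benzyloxy)-3-methoxyphenyl]propan-1-ol | COc1cc(CCCO)ccc1OCc1ccccc1 | intermediate
7 | 3-[4-(benzyloxy)-3-methoxyphenyl]propanal | COc1cc(CCC=O)ccc1OCc1ccccc1 | intermediate
8 | diethyl {2-[methoxy(methyl)amino]-2-oxoethyl}phosphonate | CCOP(=O)(CC(=O)N(C)OC)OCC | starting material
9 | (E)-5-[4-(benzyloxy)-3-methoxyphenyl]-N-methoxy-N-methylpent-2-enamide | CON(C)C(=O)/C=C/CCc1ccc(OCc2ccccc2)c(OC)c1 | intermediate
10 | lithium (S)-1-[3,4-bis(benzyloxy)-5-methoxyphenyl]-2-lithioethan-1-olate (dilithio species) | [Li]O[C@@H](C[Li])c1cc(OCc2ccccc2)c(OCc2ccccc2)c(OC)c1 | intermediate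
11 | (S,E)-1-[3,4-bis(benzyloxy)-5-methoxyphenyl]-7-[4-(benzyloxy)-3-methoxyphenyl]-1-hydroxyhept-4-en-3-one (hydroxy enone) | O[C@@H](CC(=O)/C=C/CCc1ccc(OCc2ccccc2)c(OC)c1)c1cc(OCc2ccccc2)c(OCc2ccccc2)c(OC)c1 | intermediate
12 | (2S,6S)-2-[3,4-bis(benzyloxy)-5-methoxyphenyl]-6-{2-[4-(benzyloxy)-3-methoxyphenyl]ethyl}tetrahydro-4H-pyran-4-one (2,6-cis) | COc1cc(CC[C@H]2CC(=O)C[C@@H](c3cc(OCc4ccccc4)c(OCc4ccccc4)c(OC)c3)O2)ccc1OCc1ccccc1 | intermediate
13 | lithium (2S,4S,6S)-2-[3,4-bis(benzyloxy)-5-methoxyphenyl]-6-{2-[4-(benzyloxy)-3-methoxyphenyl]ethyl}tetrahydro-2H-pyran-4-olate (axial alkoxide) | COc1cc(CC[C@H]2C[C@H](O[Li])C[C@@H](c3cc(OCc4ccccc4)c(OCc4ccccc4)c(OC)c3)O2)ccc1OCc1ccccc1 | intermediate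
14 | (2S,4S,6S)-2-[3,4-bis(benzyloxy)-5-methoxyphenyl]-6-{2-[4-(benzyloxy)-3-methoxyphenyl]ethyl}tetrahydro-2H-pyran-4-yl acetate | COc1cc(CC[C@H]2C[C@H](OC(C)=O)C[C@@H](c3cc(OCc4ccccc4)c(OCc4ccccc4)c(OC)c3)O2)ccc1OCc1ccccc1 | intermediate
15 | (2S,4S,6S)-2-(3,4-dihydroxy-5-methoxyphenyl)-6-[2-(4-hydroxy-3-methoxyphenyl)ethyl]tetrahydro-2H-pyran-4-yl acetate | COc1cc(CC[C@H]2C[C@H](OC(C)=O)C[C@@H](c3cc(O)c(O)c(OC)c3)O2)ccc1O | target

**Step count and risks**

Total steps: 9. Longest linear sequence: 6 steps (steps 1, 2, 3, 7, 8, 9; the branch through steps 4, 5, 6 is equally long).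

Step 7 (reductive lithiation, acylation, oxa-Michael closure). The dilithio species may be protonated or may eliminate before it is acylated. Residual naphthalenide may transfer electrons to the enamide or to the benzyl ethers. The carbanion may add 1,4 or deprotonate the γ-position of 9. The benzylic β-hydroxy ketone may dehydrate, and configuration at C2 may erode through retro-Michael opening on the aryl side during equilibration. The fallback sets out from ester 2 (and uses 9) and comes back at hydroxy enone 11, which closes to 12 with DBU as in step 7. Ester 2 is condensed with lithiated methyl phenyl sulfone (THF, −78 °C) to the β-keto sulfone 1-[3,4-bis(benzyloxy)-5-methoxyphenyl]-2-(phenylsulfonyl)ethan-1-one F1. Asymmetric transfer hydrogenation (RuCl[(S,S)-TsDPEN](p-cymene), HCO2H/Et3N) should give (R)-1-[3,4-bis(benzyloxy)-5-methoxyphenyl]-2-(phenylsulfonyl)ethan-1-ol F2. Its O,C-dianion (2 equiv n-BuLi, THF, −78 °C), a stabilised carbanion that does not eliminate, is acylated by 9 to (1R,4E)-1-[3,4-bis(benzyloxy)-5-methoxyphenyl]-7-[4-(benzyloxy)-3-methoxyphenyl]-1-hydroxy-2-(phenylsulfonyl)hept-4-en-3-one F3 (C2 epimers). Reductive desulfonylation (SmI2, THF/MeOH, −78 °C) then gives 11.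

Step 2 (chloromethyllithium on the ester). The tetrahedral adduct may collapse early, which leads to a second carbenoid addition and epoxide formation, or the carbenoid may decompose before it adds. The fallback sets out from 2 and comes back at 3. Acylation of dimethylsulfoxonium methylide (Me3S(O)I, KOt-Bu, THF, reflux) by 2 should give the stable ylide 1-[3,4-bis(benzyloxy)-5-methoxyphenyl]-2-[dimethyl(oxo)-λ6-sulfanylidene]ethan-1-one F4. HCl in THF at 65 °C protonates the ylide carbon, and chloride displaces dimethyl sulfoxide to give 3.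

Step 9 (hydrogenolysis). Once the para-hydroxyl is freed, the benzylic C2–O1 ring bond may be cleaved by over-reduction, or debenzylation may stop short. The fallback sets out from 14 and comes back at 15 without a new compound. It is a Lewis-acid debenzylation with BCl3 and pentamethylbenzene (CH2Cl2, −78 °C), in which the arene traps the benzyl cations and the acetate is left intact.

Further compounds
F1 | step 7 | 1-[3,4-bis(benzyloxy)-5-methoxyphenyl]-2-(phenylsulfonyl)ethan-1-one | O=C(CS(=O)(=O)c1ccccc1)c1cc(OCc2ccccc2)c(OCc2ccccc2)c(OC)c1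
F2 | step 7 | (R)-1-[3,4-bis(benzyloxy)-5-methoxyphenyl]-2-(phenylsulfonyl)ethan-1-ol | O[C@@H](CS(=O)(=O)c1ccccc1)c1cc(OCc2ccccc2)c(OCc2ccccc2)c(OC)c1
F3 | step 7 | (1R,4E)-1-[3,4-bis(benzyloxy)-5-methoxyphenyl]-7-[4-(benzyloxy)-3-methoxyphenyl]-1-hydroxy-2-(phenylsulfonyl)hept-4-en-3-one (C2 epimers) | O[C@@H](C(C(=O)/C=C/CCc1ccc(OCc2ccccc2)c(OC)c1)S(=O)(=O)c1ccccc1)c1cc(OCc2ccccc2)c(OCc2ccccc2)c(OC)c1
F4 | step 2 | 1-[3,4-bis(benzyloxy)-5-methoxyphenyl]-2-[dimethyl(oxo)-λ6-sulfanylidene]ethan-1-one | CS(C)(=O)=CC(=O)c1cc(OCc2ccccc2)c(OCc2ccccc2)c(OC)c1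
F0 | step 9 | none | none
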